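**Plan**

1. Numbering used throughout: C1 = CH3-bearing quaternary ring-fusion carbon, C2 and C3 = the two CH2 of the cyclopentane, C4 = isopropyl carbinol, C5 = ring-fusion CH, C6 = ester carbinol, C7 = ketone, C8/C9 = diol carbons, C10 = CH2.
2. Cuts: benzyl ether of the phenol; C8/C9 diol back to an enone; C8=C9 (aldol condensation, closes the seven-membered ring); C4–isopropyl; C6–C7 and the ester (acyl-anion addition with acylation in the same flask); then the cyclopentane is led back, by returning C1 from C5 to C6, to a cyclohexene that is cut at C2–C3 and C1–C6 into methacrolein and a 1-silyloxybutadiene.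
3. Forward order of rings: six-membered Diels–Alder ring (C1–C6), epoxide, semipinacol ring contraction to the cyclopentane C1–C5 with C6 extruded as CHO, side chains on C5 and C1, seven-membered ring by intramolecular aldol condensation, cis-dihydroxylation.
4. Enabling feature: C2 and C3 are the only adjacent unsubstituted CH2 groups, set between the quaternary C1 and the oxygenated C4, and C4(O)–C5(H)–C6(O) is an aldol array. A temporary C1–C6 bond therefore turns C1–C2–C3–C4–C5–C6 into the ortho/endo Diels–Alder adduct of a 1-oxygenated diene, and the same bond is later shifted to C5.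
5. Stereochemistry: C1 from the catalyst in the cycloaddition; C5 (and the oxygen on C4) relayed from the temporary C6 centre by anti epoxidation and a stereospecific anti 1,2-shift; C4 by addition anti to the C5 side chain; C6 by 1,2-induction from C5; C8/C9 by osmylation anti to the C1 methyl group.

Key step: step 2

Remark: the (S)-configured oxazaborolidinium catalyst is taken to give the (1S,2R) adduct 4; should the sense of induction be the opposite, its enantiomer is used and nothing else changes.

**Route**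

Step 1
Reactants: 1 (2E)-but-2-enal (crotonaldehyde)
Product: 2 tert-butyl[(1E)-buta-1,3-dien-1-yloxy]dimethylsilane
Conditions: t-BuMe2SiOTf, Et3N, Et2O, 0 °C to rt
Reagents that add atoms: tert-butyldimethylsilyl trifluoromethanesulfonate, CC(C)(C)[Si](C)(C)OS(=O)(=O)C(F)(F)F
Why: Silyl dienol ether formation, in which O-silylation of the enal followed by γ-deprotonation by the amine should give the conjugated (E)-1-silyloxydiene; no stereocentre is created.

Step 2
Reactants: 2 tert-butyl[(1E)-buta-1,3-dien-1-yloxy]dimethylsilane; 3 2-methylprop-2-enal (methacrolein)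
Product: 4 (1S,2R)-2-{[tert-butyl(dimethyl)silyl]oxy}-1-methylcyclohex-3-ene-1-carbaldehyde (CHO cis to the silyloxy group)
Conditions: (S)-3,3-diphenyl-1-(2-methylphenyl)tetrahydro-1H,3H-pyrrolo[1,2-c][1,3,2]oxazaborole (10 mol%), HNTf2 (10 mol%), CH2Cl2, −78 °C
Reagents that add atoms: none
Why: Catalytic enantioselective Diels–Alder reaction ([4+2] cycloaddition of an α-substituted acrolein bound to a chiral oxazaborolidinium Lewis acid, a well-precedented reaction type): the activated s-trans enal and the s-cis diene 2 combine in a concerted, asynchronous, suprafacial event that forms the C2–C3 bond (CH2 terminus of the diene to the CH2 of the dienophile) and, with it, the temporary C1–C6 bond. The six-membered ring C1–C6 is closed intermolecularly in the [4+2] mode, the C2–C3 bond being the more advanced one in the transition state because the silyloxy donor on C6 makes C3 the nucleophilic terminus and the formyl group makes C2 the electrophilic carbon, which also fixes the ortho regiochemistry. The quaternary stereocentre C1 is controlled by the catalyst, whose aryl groups shield one face of the coordinated enal so that the diene adds to the Re face of the α-carbon and C1 becomes S. The second new stereocentre, C6, is temporary and is set relative to C1 by the endo rule (formyl group endo, hence CHO cis to the silyloxy group). The step needs regio-, endo- and enantioface selectivity; the first is secured by the 1-silyloxy group of 2 and the α-formyl group of 3, the other two by the rigid catalyst–aldehyde complex at low temperature. The C1–C6 bond is not a bond of the target: it holds C1 in a ring so that its configuration can be relayed to C5 and C4, and it is shifted to C5 in step 5.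

Step 3
Reactants: 4 (1S,2R)-2-{[tert-butyl(dimethyl)silyl]oxy}-1-methylcyclohex-3-ene-1-carbaldehyde
Product: 5 tert-butyl{[(1R,6R)-6-ethenyl-6-methylcyclohex-2-en-1-yl]oxy}dimethylsilane
Conditions: Ph3PCH3Br, KN(SiMe3)2, THF, 0 °C to rt
Reagents that add atoms: methyltriphenylphosphonium bromide, C[P+](c1ccccc1)(c1ccccc1)c1ccccc1.[Br-]
Why: Wittig methylenation of the hindered, non-enolisable aldehyde should turn the formyl carbon (C10) into the vinyl group C10=C9 that later becomes the C10H2–C9 aldehyde, without touching a stereocentre.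

Step 4
Reactants: 5 tert-butyl{[(1R,6R)-6-ethenyl-6-methylcyclohex-2-en-1-yl]oxy}dimethylsilane
Product: 6 tert-butyl{[(1S,2S,3R,6S)-3-ethenyl-3-methyl-7-oxabicyclo[4.1.0]heptan-2-yl]oxy}dimethylsilane (epoxide trans to the silyloxy group, cis to the methyl group)
Conditions: mCPBA, NaHCO3, CH2Cl2, 0 °C
Reagents that add atoms: 3-chloroperoxybenzoic acid, OOC(=O)c1cccc(Cl)c1
Why: Prilezhaev epoxidation, in which the cis-disubstituted ring alkene is more nucleophilic than the vinyl group and the peracid should approach anti to the allylic silyloxy group, so that the epoxide oxygen (the future C4–O) lies on the face of the C1 methyl group.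

Step 5
Reactants: 6 tert-butyl{[(1S,2S,3R,6S)-3-ethenyl-3-methyl-7-oxabicyclo[4.1.0]heptan-2-yl]oxy}dimethylsilane
Product: 7 (1R,2R,5S)-5-{[tert-butyl(dimethyl)silyl]oxy}-2-ethenyl-2-methylcyclopentane-1-carbaldehyde (CHO cis to the silyloxy and methyl groups)
Conditions: t-BuMe2SiOTf (0.2 equiv), 2,6-di-tert-butyl-4-methylpyridine (0.3 equiv), CH2Cl2, −78 to −40 °C
Reagents that add atoms: none
Why: Semipinacol rearrangement of a 2,3-epoxy silyl ether with ring contraction: the silyl triflate activates the epoxide oxygen, the C6–C1 ring bond (the only group on C6 that can become anti-periplanar to the breaking C5–O bond, H-6 being syn to it) migrates to C5 with inversion at C5 and retention at C1 while the C6 oxygen stabilises the developing cation, and loss of the silyl group from the oxocarbenium ion gives the aldehyde and returns the catalyst, so that H-5 should end trans to the C1 methyl group and the new C4 silyl ether cis to the formyl group.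

Step 6
Reactants: 7 (1R,2R,5S)-5-{[tert-butyl(dimethyl)silyl]oxy}-2-ethenyl-2-methylcyclopentane-1-carbaldehyde; 8 2-ethyl-1,3-dithiane; 9 4-(benzyloxy)benzoyl chloride
Product: 12 (R)-[(1S,2R,5S)-5-{[tert-butyl(dimethyl)silyl]oxy}-2-ethenyl-2-methylcyclopentyl](2-ethyl-1,3-dithian-2-yl)methyl 4-(benzyloxy)benzoate, via 2-ethyl-2-lithio-1,3-dithiane 10 (not isolated), via lithium alkoxide 11 (not isolated)
Conditions: 8, n-BuLi, THF, −30 °C; then 7, −78 °C; then 9, −78 to 0 °C
Reagents that add atoms: none
Why: Corey–Seebach umpolung, in which the lithiated dithiane (a propionyl anion equivalent) adds to the α-branched aldehyde under 1,2-induction from C5 (quaternary C1 anti to the nucleophile, attack past H-5, no chelation by the silyl ether) to set C6, and the hindered lithium alkoxide is acylated in the same flask.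

Step 7
Reactants: 12 (R)-[(1S,2R,5S)-5-{[tert-butyl(dimethyl)silyl]oxy}-2-ethenyl-2-methylcyclopentyl](2-ethyl-1,3-dithian-2-yl)methyl 4-(benzyloxy)benzoate
Product: 13 (R)-[(1R,2R,5S)-2-ethenyl-5-hydroxy-2-methylcyclopentyl](2-ethyl-1,3-dithian-2-yl)methyl 4-(benzyloxy)benzoate
Conditions: HF·pyridine, pyridine, THF, 0 °C to rt
Reagents that add atoms: none
Why: Fluoride-mediated desilylation of the secondary silyl ether under slightly acidic conditions that should leave the aryl ester in place and not trigger 1,3-acyl migration.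

Step 8
Reactants: 13 (R)-[(1R,2R,5S)-2-ethenyl-5-hydroxy-2-methylcyclopentyl](2-ethyl-1,3-dithian-2-yl)methyl 4-(benzyloxy)benzoate
Product: 14 (R)-(2-ethyl-1,3-dithian-2-yl)[(1S,2R)-2-ethenyl-2-methyl-5-oxocyclopentyl]methyl 4-(benzyloxy)benzoate
Conditions: Dess–Martin periodinane, NaHCO3, dry CH2Cl2, 0 °C to rt
Reagents that add atoms: none
Why: Dess–Martin oxidation of the secondary alcohol under neutral, anhydrous conditions, chosen to avoid β-elimination of the β-acyloxy ketone, epimerisation at C5 and hydrolysis of the dithiane.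

Step 9
Reactants: 14 (R)-(2-ethyl-1,3-dithian-2-yl)[(1S,2R)-2-ethenyl-2-methyl-5-oxocyclopentyl]methyl 4-(benzyloxy)benzoate
Product: 15 (R)-(2-ethyl-1,3-dithian-2-yl)[(1S,2R,5R)-2-ethenyl-5-hydroxy-2-methyl-5-(propan-2-yl)cyclopentyl]methyl 4-(benzyloxy)benzoate
Conditions: i-PrMgCl, CeCl3, THF, −78 °C; aq. NH4Cl
Reagents that add atoms: isopropylmagnesium chloride, CC(C)[Mg]Cl
Why: Organocerium 1,2-addition to the cyclopentanone, in which the weakly basic reagent should add to the ketone much faster than to the aryl ester and without enolisation, and should attack the face anti to the bulky C5 side chain so that the isopropyl group ends trans and the C4 hydroxyl cis to that side chain.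

Step 10
Reactants: 15 (R)-(2-ethyl-1,3-dithian-2-yl)[(1S,2R,5R)-2-ethenyl-5-hydroxy-2-methyl-5-(propan-2-yl)cyclopentyl]methyl 4-(benzyloxy)benzoate
Product: 16 (1R)-1-[(1S,2R,5R)-2-ethenyl-5-hydroxy-2-methyl-5-(propan-2-yl)cyclopentyl]-2-oxobutyl 4-(benzyloxy)benzoate
Conditions: MeI, CaCO3, MeCN/H2O, 45 °C
Reagents that add atoms: water, O
Why: Alkylative hydrolysis of the 1,3-dithiane (S-methylation, ring opening, hydrolysis) should unmask the C7 ketone under near-neutral, non-oxidising conditions that spare the vinyl group, the aryl ether and the base-sensitive stereocentre C6.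

Step 11
Reactants: 16 (1R)-1-[(1S,2R,5R)-2-ethenyl-5-hydroxy-2-methyl-5-(propan-2-yl)cyclopentyl]-2-oxobutyl 4-(benzyloxy)benzoate
Product: 17 (1R)-1-[(1S,2R,5R)-2-hydroxy-5-methyl-5-(2-oxoethyl)-2-(propan-2-yl)cyclopentyl]-2-oxobutyl 4-(benzyloxy)benzoate
Conditions: PdCl2(PhCN)2 (10 mol%), CuCl2·2H2O (10 mol%), AgNO2 (5 mol%), O2 (1 atm), t-BuOH/MeNO2, rt
Reagents that add atoms: dioxygen, O=O
Why: Nitrite-modified, aldehyde-selective Wacker oxidation, in which oxygen should be delivered to the terminal carbon of the vinyl group (favoured by the adjacent quaternary carbon), while the tertiary hydroxyl group, trans to the vinyl group on the ring, cannot intercept the palladium–alkene complex.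

Step 12
Reactants: 17 (1R)-1-[(1S,2R,5R)-2-hydroxy-5-methyl-5-(2-oxoethyl)-2-(propan-2-yl)cyclopentyl]-2-oxobutyl 4-(benzyloxy)benzoate
Product: 19 (3R,3aS,4R,8aR)-3-hydroxy-6,8a-dimethyl-5-oxo-3-(propan-2-yl)-1,2,3,3a,4,5,8,8a-octahydroazulen-4-yl 4-(benzyloxy)benzoate, via aldol adduct 18 (not isolated)
Conditions: dibenzylammonium trifluoroacetate (30 mol%), toluene (high dilution), 60 °C
Reagents that add atoms: none
Why: Intramolecular aldol condensation under amine-salt catalysis, in which the C8 enol of the ethyl ketone should add to the activated C9 aldehyde in a 7-(enolendo)-exo-trig closure and lose water to give the conjugated 2-methylcycloheptenone, whereas the two conceivable five-membered closures would give strained trans-fused bicyclo[3.3.0]octanes and are reversible.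

Step 13
Reactants: 19 (3R,3aS,4R,8aR)-3-hydroxy-6,8a-dimethyl-5-oxo-3-(propan-2-yl)-1,2,3,3a,4,5,8,8a-octahydroazulen-4-yl 4-(benzyloxy)benzoate
Product: 20 (3R,3aS,4R,6S,7S,8aR)-3,6,7-trihydroxy-6,8a-dimethyl-5-oxo-3-(propan-2-yl)decahydroazulen-4-yl 4-(benzyloxy)benzoate
Conditions: OsO4 (5 mol%), NMO, citric acid, t-BuOH/H2O, rt
Reagents that add atoms: osmium tetroxide, O=[Os](=O)(=O)=O; N-methylmorpholine N-oxide, C[N+]1([O-])CCOCC1
Why: Catalytic syn-dihydroxylation with osmium tetroxide and NMO as terminal oxidant, in which the [3+2] addition to C8=C9 should take place on the face opposite the angular C1 methyl group (the face of the C6 ester and H-5) to give the cis-8,9-diol, the citric acid keeping the medium slightly acidic to speed turnover and suppress acyl migration.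

Step 14
Reactants: 20 (3R,3aS,4R,6S,7S,8aR)-3,6,7-trihydroxy-6,8a-dimethyl-5-oxo-3-(propan-2-yl)decahydroazulen-4-yl 4-(benzyloxy)benzoate
Product: 21 (3R,3aS,4R,6S,7S,8aR)-3,6,7-trihydroxy-6,8a-dimethyl-5-oxo-3-(propan-2-yl)decahydroazulen-4-yl 4-hydroxybenzoate (target)
Conditions: H2 (1 atm), Pd/C, EtOAc, rt
Reagents that add atoms: none
Why: Hydrogenolysis of the benzyl aryl ether over palladium on carbon should liberate the phenol under neutral conditions that leave the ester, the ketone and the three hydroxyl groups untouched.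

**Compound list**

1 | (2E)-but-2-enal | C/C=C/C=O | starting material
2 | tert-butyl[(1E)-buta-1,3-dien-1-yloxy]dimethylsilane | C=C/C=C/O[Si](C)(C)C(C)(C)C | intermediate
3 | 2-methylprop-2-enal | C=C(C)C=O | starting material
4 | (1S,2R)-2-{[tert-butyl(dimethyl)silyl]oxy}-1-methylcyclohex-3-ene-1-carbaldehyde | O=C[C@@]1(C)CCC=C[C@H]1O[Si](C)(C)C(C)(C)C | intermediate
5 | tert-butyl{[(1R,6R)-6-ethenyl-6-methylcyclohex-2-en-1-yl]oxy}dimethylsilane | C=C[C@@]1(C)CCC=C[C@H]1O[Si](C)(C)C(C)(C)C | intermediate
6 | tert-butyl{[(1S,2S,3R,6S)-3-ethenyl-3-methyl-7-oxabicyclo[4.1.0]heptan-2-yl]oxy}dimethylsilane | C=C[C@@]1(C)CC[C@@H]2O[C@@H]2[C@H]1O[Si](C)(C)C(C)(C)C | intermediate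
7 | (1R,2R,5S)-5-{[tert-butyl(dimethyl)silyl]oxy}-2-ethenyl-2-methylcyclopentane-1-carbaldehyde | O=C[C@H]1[C@@H](O[Si](C)(C)C(C)(C)C)CC[C@]1(C)C=C | intermediate
8 | 2-ethyl-1,3-dithiane | CCC1SCCCS1 | starting material
9 | 4-(benzyloxy)benzoyl chloride | O=C(Cl)c1ccc(OCc2ccccc2)cc1 | starting material
10 | 2-ethyl-2-lithio-1,3-dithiane | CCC1([Li])SCCCS1 | intermediate
11 | lithium (R)-[(1S,2R,5S)-5-{[tert-butyl(dimethyl)silyl]oxy}-2-ethenyl-2-methylcyclopentyl](2-ethyl-1,3-dithian-2-yl)methanolate | CCC1(SCCCS1)[C@H]([O-])[C@H]2[C@@H](O[Si](C)(C)C(C)(C)C)CC[C@]2(C)C=C.[Li+] | intermediate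
12 | (R)-[(1S,2R,5S)-5-{[tert-butyl(dimethyl)silyl]oxy}-2-ethenyl-2-methylcyclopentyl](2-ethyl-1,3-dithian-2-yl)methyl 4-(benzyloxy)benzoate | CCC1(SCCCS1)[C@H](OC(=O)c1ccc(OCc3ccccc3)cc1)[C@H]2[C@@H](O[Si](C)(C)C(C)(C)C)CC[C@]2(C)C=C | intermediate
13 | (R)-[(1R,2R,5S)-2-ethenyl-5-hydroxy-2-methylcyclopentyl](2-ethyl-1,3-dithian-2-yl)methyl 4-(benzyloxy)benzoate | CCC1(SCCCS1)[C@H](OC(=O)c1ccc(OCc3ccccc3)cc1)[C@H]2[C@@H](O)CC[C@]2(C)C=C | intermediate
14 | (R)-(2-ethyl-1,3-dithian-2-yl)[(1S,2R)-2-ethenyl-2-methyl-5-oxocyclopentyl]methyl 4-(benzyloxy)benzoate | CCC1(SCCCS1)[C@H](OC(=O)c1ccc(OCc3ccccc3)cc1)[C@H]2C(=O)CC[C@]2(C)C=C | intermediate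
15 | (R)-(2-ethyl-1,3-dithian-2-yl)[(1S,2R,5R)-2-ethenyl-5-hydroxy-2-methyl-5-(propan-2-yl)cyclopentyl]methyl 4-(benzyloxy)benzoate | CCC1(SCCCS1)[C@H](OC(=O)c1ccc(OCc3ccccc3)cc1)[C@H]2[C@](O)(C(C)C)CC[C@]2(C)C=C | intermediate
16 | (1R)-1-[(1S,2R,5R)-2-ethenyl-5-hydroxy-2-methyl-5-(propan-2-yl)cyclopentyl]-2-oxobutyl 4-(benzyloxy)benzoate | CCC(=O)[C@H](OC(=O)c1ccc(OCc3ccccc3)cc1)[C@H]2[C@](O)(C(C)C)CC[C@]2(C)C=C | intermediate
17 | (1R)-1-[(1S,2R,5R)-2-hydroxy-5-methyl-5-(2-oxoethyl)-2-(propan-2-yl)cyclopentyl]-2-oxobutyl 4-(benzyloxy)benzoate | CCC(=O)[C@H](OC(=O)c1ccc(OCc3ccccc3)cc1)[C@H]2[C@](O)(C(C)C)CC[C@]2(C)CC=O | intermediate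
18 | (3R,3aS,4R,8aR)-3,7-dihydroxy-6,8a-dimethyl-5-oxo-3-(propan-2-yl)decahydroazulen-4-yl 4-(benzyloxy)benzoate (isomers at C-6 and C-7 of the azulene) | CC(C)[C@]1(O)CC[C@]2(C)CC(O)C(C)C(=O)[C@H](OC(=O)c3ccc(OCc4ccccc4)cc3)[C@H]21 | intermediate
19 | (3R,3aS,4R,8aR)-3-hydroxy-6,8a-dimethyl-5-oxo-3-(propan-2-yl)-1,2,3,3a,4,5,8,8a-octahydroazulen-4-yl 4-(benzyloxy)benzoate | CC(C)[C@]1(O)CC[C@]2(C)CC=C(C)C(=O)[C@H](OC(=O)c3ccc(OCc4ccccc4)cc3)[C@H]21 | intermediate
20 | (3R,3aS,4R,6S,7S,8aR)-3,6,7-trihydroxy-6,8a-dimethyl-5-oxo-3-(propan-2-yl)decahydroazulen-4-yl 4-(benzyloxy)benzoate | CC(C)[C@]1(O)CC[C@]2(C)C[C@H](O)[C@](C)(O)C(=O)[C@H](OC(=O)c3ccc(OCc4ccccc4)cc3)[C@H]21 | intermediate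
21 | (3R,3aS,4R,6S,7S,8aR)-3,6,7-trihydroxy-6,8a-dimethyl-5-oxo-3-(propan-2-yl)decahydroazulen-4-yl 4-hydroxybenzoate | CC(C)[C@]1(O)CC[C@]2(C)C[C@H](O)[C@](C)(O)C(=O)[C@H](OC(=O)c3ccc(O)cc3)[C@H]21 | target

**Step count and risks**

Total step count: 14. Longest linear sequence: 14 steps (1 to 21).

The three steps most likely to fail:

Step 5. The ring-bond shift may be outrun by ionisation of the epoxide at C4 followed by a hydride shift to a ketone, or by loss of the silyl group with simple opening of the epoxide. The fallback sets out from 6: the silyl ether is cleaved (Bu4NF, THF) to the trans-epoxy alcohol (1R,2S,3R,6S)-3-ethenyl-3-methyl-7-oxabicyclo[4.1.0]heptan-2-ol F1. The rearrangement is then run as the hydroxyl-driven semipinacol of the free α-hydroxy epoxide (ZnBr2, CH2Cl2, rt), in which the metal alkoxide pushes the anti ring bond across without a free cation at C4. This should give the β-hydroxy aldehyde (1R,2R,5S)-2-ethenyl-5-hydroxy-2-methylcyclopentane-1-carbaldehyde F2, which is silylated (t-BuMe2SiOTf, 2,6-lutidine, CH2Cl2, −78 °C) to come back to the route at 7.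

Step 6. The addition of the hindered dithiane anion to the hindered aldehyde may proceed with poor facial selectivity at C6. The fallback sets out from 7 and 8: the addition is quenched with aqueous NH4Cl and the carbinol (R)-[(1S,2R,5S)-5-{[tert-butyl(dimethyl)silyl]oxy}-2-ethenyl-2-methylcyclopentyl](2-ethyl-1,3-dithian-2-yl)methanol F3 is isolated together with its C6 epimer. The mixture is oxidised (SO3·pyridine, DMSO, i-Pr2NEt; Parikh–Doering) to the ketone [(1R,2R,5S)-5-{[tert-butyl(dimethyl)silyl]oxy}-2-ethenyl-2-methylcyclopentyl](2-ethyl-1,3-dithian-2-yl)methanone F4. This is reduced under reagent control ((S)-1-methyl-3,3-diphenyltetrahydro-1H,3H-pyrrolo[1,2-c][1,3,2]oxazaborole or its enantiomer, BH3·SMe2) back to the single epimer F3, which is acylated with 9 (4-(dimethylamino)pyridine, pyridine) to come back at 12.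

Step 12. The seven-membered closure may be slow, so that intermolecular condensation or epimerisation at C6 under the condensation conditions competes. The fallback sets out from 17: a boron enolate is formed regioselectively on the ethyl side of the α-acyloxy ketone ((c-C6H11)2BCl, Me2NEt, Et2O, −78 °C) and closes onto the aldehyde in a kinetically controlled intramolecular boron aldol reaction, giving 18, which is isolated after buffered oxidative work-up. Mesylation (MeSO2Cl, Et3N, CH2Cl2, 0 °C) gives (3R,3aS,4R,8aR)-3-hydroxy-7-[(methanesulfonyl)oxy]-6,8a-dimethyl-5-oxo-3-(propan-2-yl)decahydroazulen-4-yl 4-(benzyloxy)benzoate F5, and elimination with 1,8-diazabicyclo[5.4.0]undec-7-ene comes back at 19.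

**Further compounds**

F1 | step 5 | (1R,2S,3R,6S)-3-ethenyl-3-methyl-7-oxabicyclo[4.1.0]heptan-2-ol | C=C[C@@]1(C)CC[C@@H]2O[C@@H]2[C@H]1O
F2 | step 5 | (1R,2R,5S)-2-ethenyl-5-hydroxy-2-methylcyclopentane-1-carbaldehyde | O=C[C@H]1[C@@H](O)CC[C@]1(C)C=C
F3 | step 6 | (R)-[(1S,2R,5S)-5-{[tert-butyl(dimethyl)silyl]oxy}-2-ethenyl-2-methylcyclopentyl](2-ethyl-1,3-dithian-2-yl)methanol | CCC1(SCCCS1)[C@H](O)[C@H]2[C@@H](O[Si](C)(C)C(C)(C)C)CC[C@]2(C)C=C
F4 | step 6 | [(1R,2R,5S)-5-{[tert-butyl(dimethyl)silyl]oxy}-2-ethenyl-2-methylcyclopentyl](2-ethyl-1,3-dithian-2-yl)methanone | CCC1(SCCCS1)C(=O)[C@H]2[C@@H](O[Si](C)(C)C(C)(C)C)CC[C@]2(C)C=C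
F5 | step 12 | (3R,3aS,4R,8aR)-3-hydroxy-7-[(methanesulfonyl)oxy]-6,8a-dimethyl-5-oxo-3-(propan-2-yl)decahydroazulen-4-yl 4-(benzyloxy)benzoate | CC(C)[C@]1(O)CC[C@]2(C)CC(OS(C)(=O)=O)C(C)C(=O)[C@H](OC(=O)c3ccc(OCc4ccccc4)cc3)[C@H]21
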